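**Retrosynthetic overview**
- The strategy rests on the ortho-hydroxyaryl ketone pair of the single benzene ring: C1 carries the (R)-2-methylbutanoyl group and C2 the neighbouring OH. Both bonds (C2–O and C1–C(=O)) are cut at once, back to a C1≡C2 aryne and (R)-2-methylbutanoic acid, which brings in the only stereocentre.
- The aryne comes from an ortho-silylaryl triflate with a MOM ether on O6 (next to C1, for regiocontrol) and a benzyl ether on O4. It is made from 2,4,6-trihydroxybenzaldehyde by stepwise protection, ortho-bromination, formyl-to-methyl reduction and retro-Brook/triflation.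
- After the insertion, C5 is iodinated, O2 is capped, and the acetyl group is installed by Stille coupling. Only then is O4 debenzylated and geranylated, so that no arylpalladium species ever sits beside an O-allyl ether and O4 is the only free hydroxyl at the alkylation.
- No ring is formed; the benzene ring is that of the starting aldehyde. The two MOM groups are removed last.

Key step: step 6

Remark: ring atoms are numbered throughout as C1 (2-methylbutanoyl), C2 (OH), C3 (CH3), C4 (O-geranyl), C5 (acetyl), C6 (OH); (R)-2-methylbutanoic acid is assumed to be bought enantiopure.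

**Route**

Step 1
Reactants: 1 2,4,6-trihydroxybenzaldehyde
Product: 2 2,6-dihydroxy-4-(methoxymethoxy)benzaldehyde
Conditions: MOMCl (1.05 equiv), i-Pr2NEt (1.2 equiv), THF, −10 °C to rt
Reagents that add atoms: chloromethyl methyl ether, COCCl
Why: Williamson-type O-alkylation in which the hydroxyl para to the formyl group, the most acidic one and the only one not hydrogen bonded to the carbonyl, should react first with one equivalent of MOMCl.

Step 2
Reactants: 2 2,6-dihydroxy-4-(methoxymethoxy)benzaldehyde
Product: 3 2-(benzyloxy)-6-hydroxy-4-(methoxymethoxy)benzaldehyde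
Conditions: BnBr (1.05 equiv), K2CO3 (1.1 equiv), acetone, 50 °C
Reagents that add atoms: benzyl bromide, BrCc1ccccc1
Why: Williamson ether synthesis on two equivalent hydroxyls, which should stop at mono-benzylation because the remaining hydroxyl stays locked in the hydrogen bond to the aldehyde.

Step 3
Reactants: 3 2-(benzyloxy)-6-hydroxy-4-(methoxymethoxy)benzaldehyde
Product: 4 6-(benzyloxy)-3-bromo-2-hydroxy-4-(methoxymethoxy)benzaldehyde
Conditions: NBS (1.0 equiv), MeCN, −10 to 0 °C
Reagents that add atoms: N-bromosuccinimide, O=C1CCC(=O)N1Br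
Why: Electrophilic aromatic bromination, expected at the ring carbon between the free hydroxyl and the MOM ether (ortho to the chelated phenol and less crowded than the carbon between the two ethers), as in the ortho-halogenation of 2-hydroxy-4,6-dialkoxyaryl carbonyl compounds.

Step 4
Reactants: 4 6-(benzyloxy)-3-bromo-2-hydroxy-4-(methoxymethoxy)benzaldehyde
Product: 6 3-(benzyloxy)-6-bromo-5-(methoxymethoxy)-2-methylphenol, via aryl ethyl carbonate 5 (not isolated)
Conditions: ClCO2Et, Et3N, THF, 0 °C; filter; then NaBH4, THF/H2O, 0 °C to rt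
Reagents that add atoms: none
Why: Reductive deoxygenation of a salicylaldehyde through its O-carbonate, in which hydride reduces the aldehyde, the carbonate migrates to the benzylic oxygen and is expelled to an ortho-quinone methide that a second hydride reduces to the ortho-cresol, while the bromide and both ethers are inert to NaBH4.

Step 5
Reactants: 6 3-(benzyloxy)-6-bromo-5-(methoxymethoxy)-2-methylphenol
Product: 9 3-(benzyloxy)-5-(methoxymethoxy)-2-methyl-6-(trimethylsilyl)phenyl trifluoromethanesulfonate, via aryl trimethylsilyl ether 7 (not isolated), via lithium silylphenolate 8 (not isolated)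
Conditions: HMDS, THF, 70 °C, then evaporate; n-BuLi, THF, −78 °C; Tf2O, −78 to 0 °C; NaHCO3 quench
Reagents that add atoms: hexamethyldisilazane, C[Si](C)(C)N[Si](C)(C)C; trifluoromethanesulfonic anhydride, O=S(=O)(OS(=O)(=O)C(F)(F)F)C(F)(F)F
Why: O-silylation, bromine–lithium exchange and retro-Brook rearrangement (1,3 O-to-C silyl shift) followed by O-triflation is the standard entry to ortho-silylaryl triflates, and the exchange at −78 °C should be faster than any deprotonation of the benzyl or MOM ether.

Step 6
Reactants: 9 3-(benzyloxy)-5-(methoxymethoxy)-2-methyl-6-(trimethylsilyl)phenyl trifluoromethanesulfonate; 10 (R)-2-methylbutanoic acid (1.2 equiv)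
Product: 12 (2R)-1-[4-(benzyloxy)-2-hydroxy-6-(methoxymethoxy)-3-methylphenyl]-2-methylbutan-1-one, via aryne 11 (not isolated)
Conditions: CsF (4 equiv), THF, 125 °C, sealed tube
Reagents that add atoms: none
Why: Desilylation of 9 by fluoride with loss of triflate releases aryne 11 (triple bond C1–C2); the caesium carboxylate of 10 adds through oxygen to C2, and the aryl anion left at C1 attacks the neighbouring ester carbonyl through a four-membered alkoxide that opens to the ortho-acyl phenolate (1,3 O-to-C acyl shift). The closest known reaction type is the fluoride-induced formal insertion of arynes into the C–O bond of carboxylic acids, which gives ortho-hydroxyaryl ketones from aliphatic acids. No ring is closed and no stereocentre is created; the R centre arrives with 10 and should persist because no bond to the alpha carbon is made or broken and the product is held as a phenolate that resists enolization. The step needs regioselectivity (oxygen to C2, acyl to C1) and chemoselectivity (acyl capture faster than protonation of the aryl anion). The first should come from the C6 methoxymethoxy group next to C1, whose inductive pull distorts the aryne and stabilizes negative charge at C1, and this should outweigh the steric effect of the C3 methyl and the remote C4 benzyloxy group. The second should come from excess CsF in aprotic THF, where the intramolecular acyl shift should outrun intermolecular proton transfer.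

Step 7
Reactants: 12 (2R)-1-[4-(benzyloxy)-2-hydroxy-6-(methoxymethoxy)-3-methylphenyl]-2-methylbutan-1-one
Product: 13 (2R)-1-[4-(benzyloxy)-2-hydroxy-5-iodo-6-(methoxymethoxy)-3-methylphenyl]-2-methylbutan-1-one
Conditions: NIS (1.05 equiv), MeCN, 0 °C, dark
Reagents that add atoms: N-iodosuccinimide, O=C1CCC(=O)N1I
Why: Electrophilic aromatic iodination at C5, the only unsubstituted ring carbon, which is para to the free phenol and ortho to two ether oxygens.

Step 8
Reactants: 13 (2R)-1-[4-(benzyloxy)-2-hydroxy-5-iodo-6-(methoxymethoxy)-3-methylphenyl]-2-methylbutan-1-one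
Product: 14 (2R)-1-[4-(benzyloxy)-5-iodo-2,6-bis(methoxymethoxy)-3-methylphenyl]-2-methylbutan-1-one
Conditions: MOMCl (3 equiv), i-Pr2NEt (4 equiv), n-Bu4NI (cat.), CH2Cl2, 40 °C
Reagents that add atoms: chloromethyl methyl ether, COCCl
Why: Williamson-type O-alkylation of the hydrogen-bonded C2 phenol under an amine base that is too weak to enolize the alpha-branched ketone.

Step 9
Reactants: 14 (2R)-1-[4-(benzyloxy)-5-iodo-2,6-bis(methoxymethoxy)-3-methylphenyl]-2-methylbutan-1-one; 15 tributyl(1-ethoxyvinyl)stannane (1.8 equiv)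
Product: 17 (2R)-1-[5-acetyl-4-(benzyloxy)-2,6-bis(methoxymethoxy)-3-methylphenyl]-2-methylbutan-1-one, via aryl enol ether 16 (not isolated)
Conditions: Pd(PPh3)4 (10 mol %), toluene, 100 °C; then 1 M aq. HCl, THF, 0 °C, 15 min; KF work-up
Reagents that add atoms: water, O
Why: Stille cross-coupling with the alpha-alkoxyvinylstannane as an acetyl anion equivalent under neutral conditions, followed by enol ether hydrolysis at 0 °C that should be much faster than MOM cleavage, on a substrate with no alkene that could intercept the arylpalladium intermediate.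

Step 10
Reactants: 17 (2R)-1-[5-acetyl-4-(benzyloxy)-2,6-bis(methoxymethoxy)-3-methylphenyl]-2-methylbutan-1-one
Product: 18 (2R)-1-[5-acetyl-4-hydroxy-2,6-bis(methoxymethoxy)-3-methylphenyl]-2-methylbutan-1-one
Conditions: H2 (1 atm), 10% Pd/C, EtOAc, rt
Reagents that add atoms: none
Why: Hydrogenolysis of the benzyl ether over palladium on carbon, which should leave the hindered aryl ketones, the MOM acetals and the stereocentre untouched at room temperature.

Step 11
Reactants: 18 (2R)-1-[5-acetyl-4-hydroxy-2,6-bis(methoxymethoxy)-3-methylphenyl]-2-methylbutan-1-one; 19 geranyl bromide (1.2 equiv)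
Product: 20 (2R)-1-[5-acetyl-4-{[(2E)-3,7-dimethylocta-2,6-dien-1-yl]oxy}-2,6-bis(methoxymethoxy)-3-methylphenyl]-2-methylbutan-1-one
Conditions: K2CO3 (1.5 equiv), DMF, rt
Reagents that add atoms: none
Why: Williamson ether synthesis by SN2 attack at the primary allylic carbon on the only free hydroxyl, so site selectivity is fixed by the protecting groups and the E olefin geometry is kept.

Step 12
Reactants: 20 (2R)-1-[5-acetyl-4-{[(2E)-3,7-dimethylocta-2,6-dien-1-yl]oxy}-2,6-bis(methoxymethoxy)-3-methylphenyl]-2-methylbutan-1-one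
Product: 21 (2R)-1-[5-acetyl-4-{[(2E)-3,7-dimethylocta-2,6-dien-1-yl]oxy}-2,6-dihydroxy-3-methylphenyl]-2-methylbutan-1-one (CNP0106233.1)
Conditions: p-TsOH·H2O (0.2 equiv), MeOH, rt
Reagents that add atoms: none
Why: Acid-catalysed transacetalization of the two aryl MOM ethers that sit ortho to carbonyl groups, which should be far more labile than the allylic aryl ether and the trisubstituted alkenes under catalytic acid at room temperature.

**Compound list**
1 | 2,4,6-trihydroxybenzaldehyde | O=Cc1c(O)cc(O)cc1O | starting material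
2 | 2,6-dihydroxy-4-(methoxymethoxy)benzaldehyde | O=Cc1c(O)cc(OCOC)cc1O | intermediate
3 | 2-(benzyloxy)-6-hydroxy-4-(methoxymethoxy)benzaldehyde | O=Cc1c(O)cc(OCOC)cc1OCc1ccccc1 | intermediate
4 | 6-(benzyloxy)-3-bromo-2-hydroxy-4-(methoxymethoxy)benzaldehyde | O=Cc1c(O)c(Br)c(OCOC)cc1OCc1ccccc1 | intermediate
5 | 3-(benzyloxy)-6-bromo-2-formyl-5-(methoxymethoxy)phenyl ethyl carbonate | CCOC(=O)Oc1c(Br)c(OCOC)cc(OCc2ccccc2)c1C=O | intermediate
6 | 3-(benzyloxy)-6-bromo-5-(methoxymethoxy)-2-methylphenol | Cc1c(O)c(Br)c(OCOC)cc1OCc1ccccc1 | intermediate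
7 | [3-(benzyloxy)-6-bromo-5-(methoxymethoxy)-2-methylphenoxy]trimethylsilane | Cc1c(O[Si](C)(C)C)c(Br)c(OCOC)cc1OCc1ccccc1 | intermediate
8 | lithium 3-(benzyloxy)-5-(methoxymethoxy)-2-methyl-6-(trimethylsilyl)phenolate | Cc1c([O-])c([Si](C)(C)C)c(OCOC)cc1OCc1ccccc1.[Li+] | intermediate
9 | 3-(benzyloxy)-5-(methoxymethoxy)-2-methyl-6-(trimethylsilyl)phenyl trifluoromethanesulfonate | Cc1c(OS(=O)(=O)C(F)(F)F)c([Si](C)(C)C)c(OCOC)cc1OCc1ccccc1 | intermediate
10 | (R)-2-methylbutanoic acid | CC[C@@H](C)C(=O)O | starting material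
11 | 4-(benzyloxy)-6-(methoxymethoxy)-3-methylbenzyne (1,2-didehydrobenzene, triple bond C1–C2) | CC1=C(OCc2ccccc2)C=C(OCOC)C#C1 | intermediate
12 | (2R)-1-[4-(benzyloxy)-2-hydroxy-6-(methoxymethoxy)-3-methylphenyl]-2-methylbutan-1-one | CC[C@@H](C)C(=O)c1c(O)c(C)c(OCc2ccccc2)cc1OCOC | intermediate
13 | (2R)-1-[4-(benzyloxy)-2-hydroxy-5-iodo-6-(methoxymethoxy)-3-methylphenyl]-2-methylbutan-1-one | CC[C@@H](C)C(=O)c1c(O)c(C)c(OCc2ccccc2)c(I)c1OCOC | intermediate
14 | (2R)-1-[4-(benzyloxy)-5-iodo-2,6-bis(methoxymethoxy)-3-methylphenyl]-2-methylbutan-1-one | CC[C@@H](C)C(=O)c1c(OCOC)c(C)c(OCc2ccccc2)c(I)c1OCOC | intermediate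
15 | tributyl(1-ethoxyvinyl)stannane | CCCC[Sn](CCCC)(CCCC)C(=C)OCC | starting material
16 | (2R)-1-[4-(benzyloxy)-5-(1-ethoxyethenyl)-2,6-bis(methoxymethoxy)-3-methylphenyl]-2-methylbutan-1-one | CC[C@@H](C)C(=O)c1c(OCOC)c(C)c(OCc2ccccc2)c(C(=C)OCC)c1OCOC | intermediate
17 | (2R)-1-[5-acetyl-4-(benzyloxy)-2,6-bis(methoxymethoxy)-3-methylphenyl]-2-methylbutan-1-one | CC[C@@H](C)C(=O)c1c(OCOC)c(C)c(OCc2ccccc2)c(C(C)=O)c1OCOC | intermediate
18 | (2R)-1-[5-acetyl-4-hydroxy-2,6-bis(methoxymethoxy)-3-methylphenyl]-2-methylbutan-1-one | CC[C@@H](C)C(=O)c1c(OCOC)c(C)c(O)c(C(C)=O)c1OCOC | intermediate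
19 | geranyl bromide, (2E)-1-bromo-3,7-dimethylocta-2,6-diene | BrC/C=C(\C)CCC=C(C)C | starting material
20 | (2R)-1-[5-acetyl-4-{[(2E)-3,7-dimethylocta-2,6-dien-1-yl]oxy}-2,6-bis(methoxymethoxy)-3-methylphenyl]-2-methylbutan-1-one | CC[C@@H](C)C(=O)c1c(OCOC)c(C)c(OC/C=C(\C)CCC=C(C)C)c(C(C)=O)c1OCOC | intermediate
21 | (2R)-1-[5-acetyl-4-{[(2E)-3,7-dimethylocta-2,6-dien-1-yl]oxy}-2,6-dihydroxy-3-methylphenyl]-2-methylbutan-1-one (CNP0106233.1) | CC[C@@H](C)C(=O)c1c(O)c(C)c(OC/C=C(\C)CCC=C(C)C)c(C(C)=O)c1O | target

**Step count and risks**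

Total steps: 12. Longest linear sequence: 12 (1 to 21).

Steps most likely to fail:

1. Step 6 (aryne insertion). The aryl anion may be protonated before the acyl shift, so that only O-arylation occurs; the carboxylate may add at C1 instead of C2; or the configuration may erode at 125 °C. Fallback: make the aryl–acyl bond by organolithium acylation. Bromophenol 6 is capped with MOMCl/i-Pr2NEt to give 1-(benzyloxy)-4-bromo-3,5-bis(methoxymethoxy)-2-methylbenzene F1. Acid 10 is converted with carbonyldiimidazole and N,O-dimethylhydroxylamine hydrochloride into (2R)-N-methoxy-N,2-dimethylbutanamide F2. Bromine–lithium exchange of F1 (n-BuLi, THF, −78 °C) and addition to F2, whose chelated tetrahedral adduct releases the ketone only on quench, should give (2R)-1-[4-(benzyloxy)-2,6-bis(methoxymethoxy)-3-methylphenyl]-2-methylbutan-1-one F3. Iodination of its only free ring carbon (NIS, cat. CF3CO2H, MeCN, 0 °C) rejoins the route at 14.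

2. Step 9 (Stille coupling). Transmetalation of the bulky alkoxyvinylstannane at an iodide flanked by two ortho ethers may be slow, which would lead to protodeiodination, and MOM groups may be lost during the acidic enol ether hydrolysis. Fallback: a carbonylative three-component coupling from 14 directly to 17 (PdCl2(PPh3)2, CO at 1–5 bar, tetramethylstannane, DMF, 80 °C). CO inserts into the hindered aryl–palladium bond, the small methyl group is then transferred to the acylpalladium one atom away from the ring, and no acid is needed; no new compound is passed (F0: none).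

3. Step 3 (bromination). Bromine may enter at the other free ring carbon (para to the hydroxyl), or twice. Fallback: place the silyl group by directed ortho-metalation instead of through a bromide. Aldehyde 3 is reduced first (ClCO2Et/Et3N, then NaBH4), through 3-(benzyloxy)-2-formyl-5-(methoxymethoxy)phenyl ethyl carbonate F4, to 3-(benzyloxy)-5-(methoxymethoxy)-2-methylphenol F5. Carbamoylation (Et2NCOCl, NaH, THF) gives 3-(benzyloxy)-5-(methoxymethoxy)-2-methylphenyl N,N-diethylcarbamate F6. Lithiation with s-BuLi/TMEDA at −78 °C at the carbon between the carbamate and the MOM ether, then TMSCl, gives 3-(benzyloxy)-5-(methoxymethoxy)-2-methyl-6-(trimethylsilyl)phenyl N,N-diethylcarbamate F7. LiAlH4 in THF cleaves the carbamate to 3-(benzyloxy)-5-(methoxymethoxy)-2-methyl-6-(trimethylsilyl)phenol F8. Deprotonation with n-BuLi gives lithium phenolate 8, which is triflated as in step 5 to 9.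

Further compounds
F1 | step 6 | 1-(benzyloxy)-4-bromo-3,5-bis(methoxymethoxy)-2-methylbenzene | Cc1c(OCOC)c(Br)c(OCOC)cc1OCc1ccccc1
F2 | step 6 | (2R)-N-methoxy-N,2-dimethylbutanamide | CC[C@@H](C)C(=O)N(C)OC
F3 | step 6 | (2R)-1-[4-(benzyloxy)-2,6-bis(methoxymethoxy)-3-methylphenyl]-2-methylbutan-1-one | CC[C@@H](C)C(=O)c1c(OCOC)c(C)c(OCc2ccccc2)cc1OCOC
F0 | step 9 | none | none
F4 | step 3 | 3-(benzyloxy)-2-formyl-5-(methoxymethoxy)phenyl ethyl carbonate | CCOC(=O)Oc1cc(OCOC)cc(OCc2ccccc2)c1C=O
F5 | step 3 | 3-(benzyloxy)-5-(methoxymethoxy)-2-methylphenol | Cc1c(O)cc(OCOC)cc1OCc1ccccc1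
F6 | step 3 | 3-(benzyloxy)-5-(methoxymethoxy)-2-methylphenyl N,N-diethylcarbamate | CCN(CC)C(=O)Oc1cc(OCOC)cc(OCc2ccccc2)c1C
F7 | step 3 | 3-(benzyloxy)-5-(methoxymethoxy)-2-methyl-6-(trimethylsilyl)phenyl N,N-diethylcarbamate | CCN(CC)C(=O)Oc1c([Si](C)(C)C)c(OCOC)cc(OCc2ccccc2)c1C
F8 | step 3 | 3-(benzyloxy)-5-(methoxymethoxy)-2-methyl-6-(trimethylsilyl)phenol | Cc1c(O)c([Si](C)(C)C)c(OCOC)cc1OCc1ccccc1
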